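**Strategy.** The route rests on cutting the upper pyran (ring C) at C3–C4 and at O1–C2. Upper C4 is bonded to C8 of ring D and to C4a of ring A, and the neighbouring C8a carries O1. The ring A–C4–ring D array is therefore the retron of an o-quinone methide with C4 as its exocyclic carbon, and the oxygenated C3 maps onto the α-position of an O-protected hydroxyacetaldehyde. One aminocatalytic operation should forge both bonds, close ring C as a lactol and set C3 and C4 (3R,4R, trans). Its precursor is a benzyl-protected ring A/ring D benzhydrol with a single free ortho phenol on ring A.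

Key step: step 6

Remarks on the chemistry:
- Rings A, C, B belong to the upper (epiafzelechin) unit and rings D, F, E to the lower (epicatechin) unit.
- "D-yl" stands for (2R,3R)-5,7-bis(benzyloxy)-2-[3,4-bis(benzyloxy)phenyl]-3-(tert-butyldimethylsilyloxy)chroman-8-yl. Bn = benzyl, TBS = tert-butyldimethylsilyl.
- Assumption: 3,4,5-tris(benzyloxy)benzoic acid, 4-(benzyloxy)phenylmagnesium bromide (THF solution) and (tert-butyldimethylsilyloxy)acetaldehyde are bought.
- In step 5 the aldehyde phenol is masked with a hydride base, because an amide base would leave an N–H acid that protonates the aryllithium.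

**Step 1**
Reactants: 1 (−)-epicatechin
Product: 2 5,7,3',4'-tetra-O-benzyl-(−)-epicatechin
Conditions: BnBr (4.2 equiv), K2CO3, DMF, 0 °C to rt
Reagents that add atoms: benzyl bromide, BrCc1ccccc1
Why: Williamson etherification in which carbonate deprotonates only the four phenols, so the secondary 3-OH stays free and no stereocentre is touched.

**Step 2**
Reactants: 2 5,7,3',4'-tetra-O-benzyl-(−)-epicatechin
Product: 3 8-bromo-5,7,3',4'-tetra-O-benzyl-(−)-epicatechin
Conditions: NBS (1.0 equiv), CH2Cl2, −78 °C to rt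
Reagents that add atoms: N-bromosuccinimide, O=C1CCC(=O)N1Br
Why: Electrophilic aromatic bromination of the phloroglucinol-type ring, where C8 (ortho to the ring oxygen and to 7-OBn) is the established preferred site over C6 in tetra-O-benzyl flavan-3-ols.

**Step 3**
Reactants: 3 8-bromo-5,7,3',4'-tetra-O-benzyl-(−)-epicatechin
Product: 4 8-bromo-3-O-TBS-5,7,3',4'-tetra-O-benzyl-(−)-epicatechin
Conditions: TBSCl, imidazole, DMF, rt
Reagents that add atoms: tert-butyldimethylsilyl chloride, CC(C)(C)[Si](C)(C)Cl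
Why: Imidazole-promoted O-silylation of the only free hydroxyl, which removes the acidic proton before lithiation.

**Step 4**
Reactants: 5 2,4,6-trihydroxybenzaldehyde
Product: 6 2,4-bis(benzyloxy)-6-hydroxybenzaldehyde
Conditions: BnBr (2.0 equiv), K2CO3, DMF, rt
Reagents that add atoms: benzyl bromide, BrCc1ccccc1
Why: Regioselective Williamson etherification, since after the 4-OH and one ortho OH are alkylated the last ortho OH is held in a hydrogen bond to the formyl group and resists further alkylation.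

**Step 5**
Reactants: 4 8-bromo-3-O-TBS-5,7,3',4'-tetra-O-benzyl-(−)-epicatechin; 6 2,4-bis(benzyloxy)-6-hydroxybenzaldehyde
Product: 9 [2,4-bis(benzyloxy)-6-hydroxyphenyl](D-yl)methanol as a mixture of carbinol epimers, via 8-lithio flavan 7 (not isolated), via sodium formylphenolate 8 (not isolated)
Conditions: 4, t-BuLi (2.05 equiv), THF, −78 °C; add 8 (from 6, NaH, THF, 0 °C), −78 to 0 °C; then H2O
Reagents that add atoms: none
Why: Bromine–lithium exchange followed by 1,2-addition of the aryllithium to the aldehyde, whose phenol is masked as its phenolate so that nothing protonates 7; the new carbinol centre forms without control, which is harmless because step 6 erases it.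

**Step 6**
Reactants: 9 [2,4-bis(benzyloxy)-6-hydroxyphenyl](D-yl)methanol; 10 (tert-butyldimethylsilyloxy)acetaldehyde
Product: 13 (3R,4R)-5,7-bis(benzyloxy)-3-(tert-butyldimethylsilyloxy)-4-(D-yl)chroman-2-ol as an anomeric mixture, via ring-A o-quinone methide 11 (not isolated), via catalyst-bound E-enamine 12 (not isolated)
Conditions: 10 (3 equiv), (S)-2-[diphenyl(trimethylsilyloxy)methyl]pyrrolidine (20 mol %), AcOH (20 mol %), CH2Cl2, 0 °C to rt
Reagents that add atoms: none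
Why: Acetic acid should ionise either carbinol epimer of 9 to the same planar ring-A o-quinone methide 11, the E-enamine 12 then attacks the methide carbon through its α-carbon (upper C3–C4), and the ring-A phenoxide so released adds to the iminium carbon (upper O1–C2) before hydrolysis frees the catalyst and lactol 13. The closest known reaction type is the diarylprolinol silyl ether catalysed Michael/hemiacetalisation (formal [4+2]) of in situ o-quinone methides with enolisable aldehydes, which gives trans-3,4-disubstituted chroman-2-ols, and α-silyloxy aldehydes are established enamine donors. Ring C closes in 6-exo-trig mode by oxygen attack on the iminium (or, after hydrolysis, aldehyde) carbon. C3 (R) is set by attack on the enamine face remote from the diphenyl(trimethylsilyloxy)methyl group of the (S)-catalyst, and C4 (R) by the synclinal approach that keeps ring D away from the silyloxy group, the same topicity that gives syn Michael adducts with this catalyst class; C3 can still epimerise through the open aldehyde and should settle trans to the C4 aryl, which sits pseudoaxial to avoid the peri 5-benzyloxy group, while the anomeric centre is left as a mixture because step 7 removes it. The step needs a single quinone methide and catalyst control over the distant lower-unit stereocentres: only ring A carries a free ortho hydroxyl, and the ring-F centres lie five bonds from the reacting carbon.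

**Step 7**
Reactants: 13 (3R,4R)-5,7-bis(benzyloxy)-3-(tert-butyldimethylsilyloxy)-4-(D-yl)chroman-2-ol; 14 4-(benzyloxy)phenylmagnesium bromide
Product: 16 (1S,2R,3R)-1-[4-(benzyloxy)phenyl]-3-[2,4-bis(benzyloxy)-6-hydroxyphenyl]-2-(tert-butyldimethylsilyloxy)-3-(D-yl)propan-1-ol, via ring-opened magnesium phenolate aldehyde 15 (not isolated)
Conditions: 14 (4 equiv), THF, −78 to 0 °C; then H2O
Reagents that add atoms: none
Why: Deprotonation opens the lactol to aldehyde 15, and Grignard addition under polar Felkin–Anh (non-chelation) control, with the bulky, poorly coordinating silyloxy group anti to the incoming aryl, should give the 1,2-anti carbinol with the (1S) configuration.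

**Step 8**
Reactants: 16 (1S,2R,3R)-1-[4-(benzyloxy)phenyl]-3-[2,4-bis(benzyloxy)-6-hydroxyphenyl]-2-(tert-butyldimethylsilyloxy)-3-(D-yl)propan-1-ol
Product: 17 (2R,3R,4R)-5,7-bis(benzyloxy)-2-[4-(benzyloxy)phenyl]-3-(tert-butyldimethylsilyloxy)-4-(D-yl)chromane
Conditions: PPh3, DIAD, toluene, 0 °C to rt
Reagents that add atoms: none
Why: Intramolecular Mitsunobu etherification in which the ring-A phenol displaces the activated benzylic oxygen in a 6-exo-tet SN2 closure with inversion, turning the (1S) carbinol into the (2R), 2,3-cis flavan.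

**Step 9**
Reactants: 17 (2R,3R,4R)-5,7-bis(benzyloxy)-2-[4-(benzyloxy)phenyl]-3-(tert-butyldimethylsilyloxy)-4-(D-yl)chromane
Product: 18 (2R,3R,4R)-5,7-bis(benzyloxy)-2-[4-(benzyloxy)phenyl]-4-[(2R,3R)-5,7-bis(benzyloxy)-2-[3,4-bis(benzyloxy)phenyl]-3-hydroxychroman-8-yl]chroman-3-ol
Conditions: HF·pyridine, pyridine, THF, 0 °C to rt
Reagents that add atoms: none
Why: Fluoride-driven cleavage of both secondary silyl ethers under buffered conditions that leave benzyl ethers and the interflavan bond intact, with no stereocentre involved.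

**Step 10**
Reactants: 18 the 3,3'-diol of step 9; 19 3,4,5-tris(benzyloxy)benzoic acid
Product: 20 (2R,3R,4R)-5,7-bis(benzyloxy)-2-[4-(benzyloxy)phenyl]-4-[(2R,3R)-5,7-bis(benzyloxy)-2-[3,4-bis(benzyloxy)phenyl]-3-[3,4,5-tris(benzyloxy)benzoyloxy]chroman-8-yl]chroman-3-yl 3,4,5-tris(benzyloxy)benzoate
Conditions: 19 (4 equiv), DCC, DMAP, CH2Cl2, rt to 40 °C
Reagents that add atoms: none
Why: Steglich esterification of both secondary alcohols through the acylpyridinium species, which acylates oxygen with retention at C3 of each unit.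

**Step 11**
Reactants: 20 the perbenzylated digallate of step 10
Product: 21 epiafzelechin 3-O-gallate-(4β→8)-epicatechin 3-O-gallate (target)
Conditions: H2 (1 atm), Pd(OH)2/C, THF/MeOH/H2O, rt
Reagents that add atoms: none
Why: Catalytic hydrogenolysis of all thirteen benzyl ethers under neutral conditions, which should spare the gallate esters, the cyclic benzylic C2–O1 bonds and the C4–C8 bond.

**Compound list**

1 | (−)-epicatechin, (2R,3R)-2-(3,4-dihydroxyphenyl)chromane-3,5,7-triol | O[C@@H]1Cc2c(O)cc(O)cc2O[C@@H]1c1ccc(O)c(O)c1 | starting material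

2 | 5,7,3',4'-tetra-O-benzyl-(−)-epicatechin, (2R,3R)-5,7-bis(benzyloxy)-2-[3,4-bis(benzyloxy)phenyl]chroman-3-ol | O[C@@H]1Cc2c(OCc3ccccc3)cc(OCc3ccccc3)cc2O[C@@H]1c1ccc(OCc2ccccc2)c(OCc2ccccc2)c1 | intermediate

3 | (2R,3R)-8-bromo-5,7-bis(benzyloxy)-2-[3,4-bis(benzyloxy)phenyl]chroman-3-ol | O[C@@H]1Cc2c(OCc3ccccc3)cc(OCc3ccccc3)c(Br)c2O[C@@H]1c1ccc(OCc2ccccc2)c(OCc2ccccc2)c1 | intermediate

4 | (2R,3R)-8-bromo-5,7-bis(benzyloxy)-2-[3,4-bis(benzyloxy)phenyl]-3-(tert-butyldimethylsilyloxy)chromane | CC(C)(C)[Si](C)(C)O[C@@H]1Cc2c(OCc3ccccc3)cc(OCc3ccccc3)c(Br)c2O[C@@H]1c1ccc(OCc2ccccc2)c(OCc2ccccc2)c1 | intermediate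

5 | 2,4,6-trihydroxybenzaldehyde | O=Cc1c(O)cc(O)cc1O | starting material

6 | 2,4-bis(benzyloxy)-6-hydroxybenzaldehyde | O=Cc1c(O)cc(OCc2ccccc2)cc1OCc1ccccc1 | intermediate

7 | (2R,3R)-5,7-bis(benzyloxy)-2-[3,4-bis(benzyloxy)phenyl]-3-(tert-butyldimethylsilyloxy)chroman-8-yllithium | CC(C)(C)[Si](C)(C)O[C@@H]1Cc2c(OCc3ccccc3)cc(OCc3ccccc3)c([Li])c2O[C@@H]1c1ccc(OCc2ccccc2)c(OCc2ccccc2)c1 | intermediate

8 | sodium 3,5-bis(benzyloxy)-2-formylphenolate | [Na+].[O-]c1cc(OCc2ccccc2)cc(OCc2ccccc2)c1C=O | intermediate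

9 | [2,4-bis(benzyloxy)-6-hydroxyphenyl](D-yl)methanol, both carbinol epimers | OC(c1c(O)cc(OCc2ccccc2)cc1OCc1ccccc1)c1c(OCc2ccccc2)cc(OCc2ccccc2)c2c1O[C@H](c1ccc(OCc3ccccc3)c(OCc3ccccc3)c1)[C@H](O[Si](C)(C)C(C)(C)C)C2 | intermediate

10 | (tert-butyldimethylsilyloxy)acetaldehyde | O=CCO[Si](C)(C)C(C)(C)C | starting material

11 | 3,5-bis(benzyloxy)-6-[(D-yl)methylidene]cyclohexa-2,4-dien-1-one (ring-A o-quinone methide) | O=C1C=C(OCc2ccccc2)C=C(OCc2ccccc2)C1=Cc1c(OCc2ccccc2)cc(OCc2ccccc2)c2c1O[C@H](c1ccc(OCc3ccccc3)c(OCc3ccccc3)c1)[C@H](O[Si](C)(C)C(C)(C)C)C2 | intermediate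

12 | (S)-1-[(E)-2-(tert-butyldimethylsilyloxy)ethenyl]-2-[diphenyl(trimethylsilyloxy)methyl]pyrrolidine | C[Si](C)(C)OC(c1ccccc1)(c1ccccc1)[C@@H]1CCCN1/C=C/O[Si](C)(C)C(C)(C)C | intermediate

13 | (3R,4R)-5,7-bis(benzyloxy)-3-(tert-butyldimethylsilyloxy)-4-(D-yl)chroman-2-ol, anomeric mixture | CC(C)(C)[Si](C)(C)O[C@@H]1[C@@H](c2c(OCc3ccccc3)cc(OCc3ccccc3)c3c2O[C@H](c2ccc(OCc4ccccc4)c(OCc4ccccc4)c2)[C@H](O[Si](C)(C)C(C)(C)C)C3)c2c(OCc3ccccc3)cc(OCc3ccccc3)cc2OC1O | intermediate

14 | 4-(benzyloxy)phenylmagnesium bromide | Br[Mg]c1ccc(OCc2ccccc2)cc1 | starting material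

15 | (2R,3R)-3-[2,4-bis(benzyloxy)-6-(bromomagnesiooxy)phenyl]-2-(tert-butyldimethylsilyloxy)-3-(D-yl)propanal | O=C[C@H](O[Si](C)(C)C(C)(C)C)[C@@H](c1c(OCc2ccccc2)cc(OCc2ccccc2)c2c1O[C@H](c1ccc(OCc3ccccc3)c(OCc3ccccc3)c1)[C@H](O[Si](C)(C)C(C)(C)C)C2)c1c(O[Mg]Br)cc(OCc2ccccc2)cc1OCc1ccccc1 | intermediate

16 | (1S,2R,3R)-1-[4-(benzyloxy)phenyl]-3-[2,4-bis(benzyloxy)-6-hydroxyphenyl]-2-(tert-butyldimethylsilyloxy)-3-(D-yl)propan-1-ol | O[C@@H](c1ccc(OCc2ccccc2)cc1)[C@H](O[Si](C)(C)C(C)(C)C)[C@@H](c1c(OCc2ccccc2)cc(OCc2ccccc2)c2c1O[C@H](c1ccc(OCc3ccccc3)c(OCc3ccccc3)c1)[C@H](O[Si](C)(C)C(C)(C)C)C2)c1c(O)cc(OCc2ccccc2)cc1OCc1ccccc1 | intermediate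

17 | (2R,3R,4R)-5,7-bis(benzyloxy)-2-[4-(benzyloxy)phenyl]-3-(tert-butyldimethylsilyloxy)-4-(D-yl)chromane | CC(C)(C)[Si](C)(C)O[C@@H]1[C@@H](c2c(OCc3ccccc3)cc(OCc3ccccc3)c3c2O[C@H](c2ccc(OCc4ccccc4)c(OCc4ccccc4)c2)[C@H](O[Si](C)(C)C(C)(C)C)C3)c2c(OCc3ccccc3)cc(OCc3ccccc3)cc2O[C@@H]1c1ccc(OCc2ccccc2)cc1 | intermediate

18 | (2R,3R,4R)-5,7-bis(benzyloxy)-2-[4-(benzyloxy)phenyl]-4-[(2R,3R)-5,7-bis(benzyloxy)-2-[3,4-bis(benzyloxy)phenyl]-3-hydroxychroman-8-yl]chroman-3-ol | O[C@@H]1[C@@H](c2c(OCc3ccccc3)cc(OCc3ccccc3)c3c2O[C@H](c2ccc(OCc4ccccc4)c(OCc4ccccc4)c2)[C@H](O)C3)c2c(OCc3ccccc3)cc(OCc3ccccc3)cc2O[C@@H]1c1ccc(OCc2ccccc2)cc1 | intermediate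

19 | 3,4,5-tris(benzyloxy)benzoic acid | OC(=O)c1cc(OCc2ccccc2)c(OCc2ccccc2)c(OCc2ccccc2)c1 | starting material

20 | perbenzylated 3,3'-di-O-gallate (full name in step 10) | O=C(O[C@@H]1[C@@H](c2c(OCc3ccccc3)cc(OCc3ccccc3)c3c2O[C@H](c2ccc(OCc4ccccc4)c(OCc4ccccc4)c2)[C@H](OC(=O)c2cc(OCc4ccccc4)c(OCc4ccccc4)c(OCc4ccccc4)c2)C3)c2c(OCc3ccccc3)cc(OCc3ccccc3)cc2O[C@@H]1c1ccc(OCc2ccccc2)cc1)c1cc(OCc2ccccc2)c(OCc2ccccc2)c(OCc2ccccc2)c1 | intermediate

21 | epiafzelechin 3-O-gallate-(4β→8)-epicatechin 3-O-gallate, upper unit (2R,3R,4R), lower unit (2R,3R) | O=C(O[C@@H]1[C@@H](c2c(O)cc(O)c3c2O[C@H](c2ccc(O)c(O)c2)[C@H](OC(=O)c2cc(O)c(O)c(O)c2)C3)c2c(O)cc(O)cc2O[C@@H]1c1ccc(O)cc1)c1cc(O)c(O)c(O)c1 | target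

**Step count and risk**

Total: 11 steps. Longest linear sequence: 10 steps (1, 2, 3, 5, 6, 7, 8, 9, 10, 11).

Steps most likely to fail:

Step 6. The heavily donor-stabilised quinone methide may be captured slowly by the enamine, so that self-condensation through C6 of ring D, acid-induced loss of silyl groups or eroded face selectivity at C4 takes over. The fallback sets out from 9 and returns to 13. Benzhydrol 9 would be treated with p-toluenesulfinic acid (CH2Cl2, rt) to give the benzylic sulfone, [2,4-bis(benzyloxy)-6-hydroxyphenyl](D-yl)methyl p-tolyl sulfone F1. F1 would then be stirred with aldehyde 10, the same prolinol silyl ether and solid NaHCO3 in CH2Cl2. Base-induced 1,4-elimination of sulfinate releases quinone methide 11 slowly in a non-acidic medium, which is the known base-triggered variant of the aminocatalytic quinone methide/aldehyde annulation, and lactol 13 should result. A C4-epimeric lactol would be a diastereomer and could be removed by chromatography.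

Step 7. Delivery of the aryl group may be steered by the magnesium phenolate, or the lactol may open incompletely, so that the carbinol forms with poor facial selectivity. The fallback sets out from 13 and returns to 16. Lactol 13 would be oxidised with Ag2CO3 on Celite (toluene, 80 °C) to the lactone, (3R,4R)-5,7-bis(benzyloxy)-3-(tert-butyldimethylsilyloxy)-4-(D-yl)chroman-2-one F2. Opening with MeNHOMe·HCl and i-PrMgCl (THF, −20 °C) would give the Weinreb amide F3. Grignard reagent 14 (THF, 0 °C) would convert F3 into the aryl ketone F4. Reagent-controlled Corey–Bakshi–Shibata reduction ((S)-Me-CBS oxazaborolidine, excess BH3·SMe2, THF, −20 °C), with the aryl group as the large substituent, should then give the (1S) carbinol 16.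

Step 8. The activated p-benzyloxybenzylic alcohol may ionise before the phenol attacks, so that inversion is lost through a benzylic cation or elimination occurs. The fallback sets out from 13 and returns to 17. Commercial 4-chlorophenylmagnesium bromide would be added to 13 (THF, −78 to 0 °C) to give the chloro diol, (1S,2R,3R)-1-(4-chlorophenyl)-3-[2,4-bis(benzyloxy)-6-hydroxyphenyl]-2-(tert-butyldimethylsilyloxy)-3-(D-yl)propan-1-ol F5. The chloro substituent disfavours the benzylic cation, so Mitsunobu closure (PPh3, DIAD, toluene) should proceed with clean inversion to the chloroflavan, (2R,3R,4R)-5,7-bis(benzyloxy)-2-(4-chlorophenyl)-3-(tert-butyldimethylsilyloxy)-4-(D-yl)chromane F6. Palladium-catalysed C–O coupling of F6 with benzyl alcohol ([Pd(C3H5)Cl]2, RockPhos, Cs2CO3, toluene, 90 °C) would install the 4'-benzyloxy group and give 17.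

**Further compounds**

F1 | step 6 | [2,4-bis(benzyloxy)-6-hydroxyphenyl](D-yl)methyl p-tolyl sulfone, both epimers | Cc1ccc(cc1)S(=O)(=O)C(c1c(O)cc(OCc2ccccc2)cc1OCc1ccccc1)c1c(OCc2ccccc2)cc(OCc2ccccc2)c2c1O[C@H](c1ccc(OCc3ccccc3)c(OCc3ccccc3)c1)[C@H](O[Si](C)(C)C(C)(C)C)C2

F2 | step 7 | (3R,4R)-5,7-bis(benzyloxy)-3-(tert-butyldimethylsilyloxy)-4-(D-yl)chroman-2-one | CC(C)(C)[Si](C)(C)O[C@@H]1[C@@H](c2c(OCc3ccccc3)cc(OCc3ccccc3)c3c2O[C@H](c2ccc(OCc4ccccc4)c(OCc4ccccc4)c2)[C@H](O[Si](C)(C)C(C)(C)C)C3)c2c(OCc3ccccc3)cc(OCc3ccccc3)cc2OC1=O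

F3 | step 7 | (2R,3R)-3-[2,4-bis(benzyloxy)-6-hydroxyphenyl]-2-(tert-butyldimethylsilyloxy)-N-methoxy-N-methyl-3-(D-yl)propanamide | CON(C)C(=O)[C@H](O[Si](C)(C)C(C)(C)C)[C@@H](c1c(OCc2ccccc2)cc(OCc2ccccc2)c2c1O[C@H](c1ccc(OCc3ccccc3)c(OCc3ccccc3)c1)[C@H](O[Si](C)(C)C(C)(C)C)C2)c1c(O)cc(OCc2ccccc2)cc1OCc1ccccc1

F4 | step 7 | (2R,3R)-1-[4-(benzyloxy)phenyl]-3-[2,4-bis(benzyloxy)-6-hydroxyphenyl]-2-(tert-butyldimethylsilyloxy)-3-(D-yl)propan-1-one | O=C(c1ccc(OCc2ccccc2)cc1)[C@H](O[Si](C)(C)C(C)(C)C)[C@@H](c1c(OCc2ccccc2)cc(OCc2ccccc2)c2c1O[C@H](c1ccc(OCc3ccccc3)c(OCc3ccccc3)c1)[C@H](O[Si](C)(C)C(C)(C)C)C2)c1c(O)cc(OCc2ccccc2)cc1OCc1ccccc1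

F5 | step 8 | (1S,2R,3R)-1-(4-chlorophenyl)-3-[2,4-bis(benzyloxy)-6-hydroxyphenyl]-2-(tert-butyldimethylsilyloxy)-3-(D-yl)propan-1-ol | O[C@@H](c1ccc(Cl)cc1)[C@H](O[Si](C)(C)C(C)(C)C)[C@@H](c1c(OCc2ccccc2)cc(OCc2ccccc2)c2c1O[C@H](c1ccc(OCc3ccccc3)c(OCc3ccccc3)c1)[C@H](O[Si](C)(C)C(C)(C)C)C2)c1c(O)cc(OCc2ccccc2)cc1OCc1ccccc1

F6 | step 8 | (2R,3R,4R)-5,7-bis(benzyloxy)-2-(4-chlorophenyl)-3-(tert-butyldimethylsilyloxy)-4-(D-yl)chromane | CC(C)(C)[Si](C)(C)O[C@@H]1[C@@H](c2c(OCc3ccccc3)cc(OCc3ccccc3)c3c2O[C@H](c2ccc(OCc4ccccc4)c(OCc4ccccc4)c2)[C@H](O[Si](C)(C)C(C)(C)C)C3)c2c(OCc3ccccc3)cc(OCc3ccccc3)cc2O[C@@H]1c1ccc(Cl)cc1
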